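**Retrosynthetic overview**
- After MOM removal, the target is cut between the β-carbon of the ketone and C6 of the chromene: a chromenyl bromide plus the β-carbanion of the aryl ketone (a ketone homoenolate), stored as a 1-arylcyclopropanol and released on palladium.
- The 1-arylcyclopropanol comes from Kulinkovich cyclopropanation of MOM-protected methyl 2,4-dihydroxybenzoate.
- The bromochromenol comes from one thermal cascade on a mixed bis-ether of 4-bromocatechol: the 1,1-dimethylallyl ether gives the C-prenyl group (aromatic Claisen) and the 1,1-dimethylpropargyl ether gives the 2,2-dimethylpyran ring.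
- The mixed bis-ether comes from catechol by mono-propargylation, bromination para to the free OH (this fixes which oxygen becomes which), semi-hydrogenation and a second propargylation.
- Ring order: both benzene rings are bought; the pyran ring is formed in step 5; the cyclopropane is made in step 7 and opened again in step 8.

Assumption: the target SMILES contains no stereocentre and no stereogenic double bond, so the compound is achiral and "single enantiomer" is taken to mean the structure as drawn.

**Step 1**
Reactants: 1 catechol (3 equiv); 2 3-chloro-3-methylbut-1-yne (1 equiv)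
Product: 3 2-[(2-methylbut-3-yn-2-yl)oxy]phenol
Conditions: K2CO3 (1.5 equiv), KI (0.1 equiv), acetone, 56 °C, N2, 24 h; excess 1 removed by aqueous wash
Reagents that add atoms: 3-chloro-3-methylbut-1-yne (compound 2), C#CC(C)(C)Cl
Why: Williamson-type O-alkylation with a tertiary propargylic chloride; catechol is symmetric and used in excess, so the monoether is the main product and no regiochemical question arises.

**Step 2**
Reactants: 3 2-[(2-methylbut-3-yn-2-yl)oxy]phenol
Product: 4 4-bromo-2-[(2-methylbut-3-yn-2-yl)oxy]phenol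
Conditions: NBS (1.0 equiv), MeCN, −20 to 0 °C
Reagents that add atoms: N-bromosuccinimide, O=C1CCC(=O)N1Br
Why: Electrophilic aromatic bromination goes para to the free OH, which is a much stronger director than the twisted, hindered tert-alkyl ether oxygen, and the terminal alkyne is inert to NBS at this temperature.

**Step 3**
Reactants: 4 4-bromo-2-[(2-methylbut-3-yn-2-yl)oxy]phenol
Product: 5 4-bromo-2-[(2-methylbut-3-en-2-yl)oxy]phenol
Conditions: H2 (1 atm), Pd/CaCO3 poisoned with Pb(OAc)2, quinoline, EtOAc, 20 °C, stopped after 1 equiv H2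
Reagents that add atoms: none
Why: Lindlar-type semi-hydrogenation stops at the terminal alkene, and the poisoned palladium surface does not cleave the aryl bromide at 1 atm.

**Step 4**
Reactants: 5 4-bromo-2-[(2-methylbut-3-en-2-yl)oxy]phenol; 2 3-chloro-3-methylbut-1-yne (1.5 equiv)
Product: 6 4-bromo-2-[(2-methylbut-3-en-2-yl)oxy]-1-[(2-methylbut-3-yn-2-yl)oxy]benzene
Conditions: CuCl2·2H2O (1 mol%), DBU (1.6 equiv), MeCN, 0 °C, 6 h
Reagents that add atoms: 3-chloro-3-methylbut-1-yne (compound 2), C#CC(C)(C)Cl
Why: Copper-catalysed propargylic etherification through a copper acetylide/allenylidene works on hindered phenols at 0 °C, cold enough that the 1,1-dimethylallyl ether does not rearrange early.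

**Step 5**
Reactants: 6 4-bromo-2-[(2-methylbut-3-en-2-yl)oxy]-1-[(2-methylbut-3-yn-2-yl)oxy]benzene
Product: 9 6-bromo-2,2-dimethyl-7-(3-methylbut-2-en-1-yl)-2H-chromen-8-ol, via C-prenyl phenol propargyl ether 7 (not isolated), via allenylcatechol 8 (not isolated)
Conditions: PhNEt2 (0.1 M), 130 °C, 2 h, then 190 °C, 6 h, N2
Reagents that add atoms: none
Why: Tandem aromatic Claisen and propargyl Claisen rearrangements, each with only one free ortho position: the allyl ether delivers a normal prenyl group between OH and Br by allylic inversion, and the propargyl ether gives the allene, which closes to the 2,2-dimethyl-2H-chromene by 1,5-H shift and 6π oxa-electrocyclisation.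

**Step 6**
Reactants: 10 methyl 2,4-dihydroxybenzoate
Product: 11 methyl 2,4-bis(methoxymethoxy)benzoate
Conditions: NaH (2.5 equiv), MOMCl (2.5 equiv), DMF, 0 to 20 °C
Reagents that add atoms: chloromethyl methyl ether, COCCl
Why: Williamson etherification of both sodium phenoxides (the hydrogen-bonded 2-OH included) gives acetals that survive Grignard reagents and carbonate base.

**Step 7**
Reactants: 11 methyl 2,4-bis(methoxymethoxy)benzoate; 12 ethylmagnesium bromide (3.2 equiv)
Product: 13 1-[2,4-bis(methoxymethoxy)phenyl]cyclopropan-1-ol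
Conditions: EtMgBr added over 2 h, Ti(OiPr)4 (0.3 equiv), THF, 0 to 20 °C; then aq NH4Cl
Reagents that add atoms: ethylmagnesium bromide (compound 12), CC[Mg]Br
Why: Kulinkovich cyclopropanation, in which the titanacyclopropane made catalytically from two ethyl groups adds twice to the ester carbonyl, turning the ester carbon into the carbinol carbon and supplying the two CH2 groups.

**Step 8**
Reactants: 9 6-bromo-2,2-dimethyl-7-(3-methylbut-2-en-1-yl)-2H-chromen-8-ol; 13 1-[2,4-bis(methoxymethoxy)phenyl]cyclopropan-1-ol (1.5 equiv)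
Product: 14 1-[2,4-bis(methoxymethoxy)phenyl]-3-[8-hydroxy-2,2-dimethyl-7-(3-methylbut-2-en-1-yl)-2H-chromen-6-yl]propan-1-one
Conditions: Pd(OAc)2 (5 mol%), XPhos (10 mol%), Cs2CO3 (3 equiv), toluene, 80 °C, N2
Reagents that add atoms: none
Why: Palladium-catalysed ring-opening cross-coupling of a cyclopropanol: 9 adds oxidatively to zerovalent palladium, the cesium cyclopropoxide undergoes strain-driven β-carbon elimination to a divalent palladium homoenolate (either CH2 is equivalent), and the bulky biaryl phosphine makes reductive elimination faster than β-hydride elimination.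

**Step 9**
Reactants: 14 1-[2,4-bis(methoxymethoxy)phenyl]-3-[8-hydroxy-2,2-dimethyl-7-(3-methylbut-2-en-1-yl)-2H-chromen-6-yl]propan-1-one
Product: 15 1-(2,4-dihydroxyphenyl)-3-[8-hydroxy-2,2-dimethyl-7-(3-methylbut-2-en-1-yl)-2H-chromen-6-yl]propan-1-one (CNP0290651.0)
Conditions: 3 M aq HCl, MeOH, 45 °C, 3 h
Reagents that add atoms: none
Why: Acid-catalysed transacetalisation to methanol removes both MOM groups under dilute, warm conditions that are normally too mild to cyclise an ortho-prenylphenol or open the chromene.

**Compound list**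
1 | catechol (benzene-1,2-diol) | Oc1ccccc1O | starting material
2 | 3-chloro-3-methylbut-1-yne | C#CC(C)(C)Cl | starting material
3 | 2-[(2-methylbut-3-yn-2-yl)oxy]phenol | C#CC(C)(C)Oc1ccccc1O | intermediate
4 | 4-bromo-2-[(2-methylbut-3-yn-2-yl)oxy]phenol | C#CC(C)(C)Oc1cc(Br)ccc1O | intermediate
5 | 4-bromo-2-[(2-methylbut-3-en-2-yl)oxy]phenol | C=CC(C)(C)Oc1cc(Br)ccc1O | intermediate
6 | 4-bromo-2-[(2-methylbut-3-en-2-yl)oxy]-1-[(2-methylbut-3-yn-2-yl)oxy]benzene | C=CC(C)(C)Oc1cc(Br)ccc1OC(C)(C)C#C | intermediate
7 | 3-bromo-2-(3-methylbut-2-en-1-yl)-6-[(2-methylbut-3-yn-2-yl)oxy]phenol | C#CC(C)(C)Oc1ccc(Br)c(CC=C(C)C)c1O | intermediate (not isolated)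
8 | 4-bromo-3-(3-methylbut-2-en-1-yl)-6-(3-methylbuta-1,2-dien-1-yl)benzene-1,2-diol | CC(C)=C=Cc1cc(Br)c(CC=C(C)C)c(O)c1O | intermediate (not isolated)
9 | 6-bromo-2,2-dimethyl-7-(3-methylbut-2-en-1-yl)-2H-chromen-8-ol | CC(C)=CCc1c(Br)cc2C=CC(C)(C)Oc2c1O | intermediate
10 | methyl 2,4-dihydroxybenzoate | COC(=O)c1ccc(O)cc1O | starting material
11 | methyl 2,4-bis(methoxymethoxy)benzoate | COCOc1ccc(C(=O)OC)c(OCOC)c1 | intermediate
12 | ethylmagnesium bromide | CC[Mg]Br | starting material
13 | 1-[2,4-bis(methoxymethoxy)phenyl]cyclopropan-1-ol | COCOc1ccc(C2(O)CC2)c(OCOC)c1 | intermediate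
14 | 1-[2,4-bis(methoxymethoxy)phenyl]-3-[8-hydroxy-2,2-dimethyl-7-(3-methylbut-2-en-1-yl)-2H-chromen-6-yl]propan-1-one | CC(C)=CCc1c(CCC(=O)c2ccc(OCOC)cc2OCOC)cc2C=CC(C)(C)Oc2c1O | intermediate
15 | 1-(2,4-dihydroxyphenyl)-3-[8-hydroxy-2,2-dimethyl-7-(3-methylbut-2-en-1-yl)-2H-chromen-6-yl]propan-1-one | CC(C)=CCc1c(CCC(=O)c2ccc(O)cc2O)cc2c(c1O)OC(C)(C)C=C2 | target

**Step count and risks**
Total: 9 steps. Longest linear sequence: 7 steps (steps 1, 2, 3, 4, 5, 8, 9); steps 6 and 7 form the second branch.

The three steps most likely to fail: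

Step 8 (key coupling). The bromide is electron-rich, has an ortho prenyl group and carries a free phenol that becomes a cesium phenoxide. Oxidative addition may be slow, and the cyclopropanol may instead be lost by β-hydride elimination to the aryl vinyl ketone or by base-induced opening to the propiophenone. The fallback changes the coupling partner and the endgame rather than the catalyst. It sets out from 9, which is capped with NaH and MOMCl in DMF to give 6-bromo-8-(methoxymethoxy)-2,2-dimethyl-7-(3-methylbut-2-en-1-yl)-2H-chromene F2. This phenoxide-free bromide is coupled with 13 to give 1-[2,4-bis(methoxymethoxy)phenyl]-3-[8-(methoxymethoxy)-2,2-dimethyl-7-(3-methylbut-2-en-1-yl)-2H-chromen-6-yl]propan-1-one F3. Aqueous HCl in MeOH then removes all three MOM groups, and the fallback comes back to the route at 15.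

Step 4 (second tert-alkyl ether next to the first). Two tertiary ethers on neighbouring oxygens are crowded, so the alkylation may stall or the allyl ether may be lost. The fallback reverses the order of events and uses sterics for regiocontrol. It sets out from 5, which is heated alone in PhNEt2 at 130 °C so that the Claisen rearrangement comes first and gives 4-bromo-3-(3-methylbut-2-en-1-yl)benzene-1,2-diol F1. Copper-catalysed alkylation with 2 (1.05 equiv, DBU, CuCl2·2H2O, MeCN, −10 °C) should then take the hydroxyl para to bromine, because the other is flanked by the prenyl group. The fallback comes back to the route at 7, which is isolated and heated as in step 5 to give 9.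

Step 9 (acid on an ortho-prenylphenol). Acid can add the 8-OH across the prenyl double bond to give a chroman, or hydrate the chromene. The fallback replaces the acid-labile acetals with fluoride-labile silyl ethers and sets out from 10. TIPSOTf and 2,6-lutidine give methyl 2,4-bis[(triisopropylsilyl)oxy]benzoate F4; the bulky silyl group is chosen so that it does not migrate to the cyclopropoxide. Kulinkovich cyclopropanation gives 1-{2,4-bis[(triisopropylsilyl)oxy]phenyl}cyclopropan-1-ol F5. Coupling with 9 under the step 8 conditions gives 1-{2,4-bis[(triisopropylsilyl)oxy]phenyl}-3-[8-hydroxy-2,2-dimethyl-7-(3-methylbut-2-en-1-yl)-2H-chromen-6-yl]propan-1-one F6. TBAF buffered with AcOH in THF at 0 °C then frees both phenols, and the fallback comes back to the route at 15.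

**Further compounds**
F1 | step 4 | 4-bromo-3-(3-methylbut-2-en-1-yl)benzene-1,2-diol | CC(C)=CCc1c(Br)ccc(O)c1O
F2 | step 8 | 6-bromo-8-(methoxymethoxy)-2,2-dimethyl-7-(3-methylbut-2-en-1-yl)-2H-chromene | CC(C)=CCc1c(Br)cc2C=CC(C)(C)Oc2c1OCOC
F3 | step 8 | 1-[2,4-bis(methoxymethoxy)phenyl]-3-[8-(methoxymethoxy)-2,2-dimethyl-7-(3-methylbut-2-en-1-yl)-2H-chromen-6-yl]propan-1-one | CC(C)=CCc1c(CCC(=O)c2ccc(OCOC)cc2OCOC)cc2C=CC(C)(C)Oc2c1OCOC
F4 | step 9 | methyl 2,4-bis[(triisopropylsilyl)oxy]benzoate | COC(=O)c1ccc(O[Si](C(C)C)(C(C)C)C(C)C)cc1O[Si](C(C)C)(C(C)C)C(C)C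
F5 | step 9 | 1-{2,4-bis[(triisopropylsilyl)oxy]phenyl}cyclopropan-1-ol | OC1(CC1)c1ccc(O[Si](C(C)C)(C(C)C)C(C)C)cc1O[Si](C(C)C)(C(C)C)C(C)C
F6 | step 9 | 1-{2,4-bis[(triisopropylsilyl)oxy]phenyl}-3-[8-hydroxy-2,2-dimethyl-7-(3-methylbut-2-en-1-yl)-2H-chromen-6-yl]propan-1-one | CC(C)=CCc1c(CCC(=O)c2ccc(O[Si](C(C)C)(C(C)C)C(C)C)cc2O[Si](C(C)C)(C(C)C)C(C)C)cc2C=CC(C)(C)Oc2c1O
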